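**Plan**

- Retrosynthesis: the N–O pivaloyloxymethyl group comes off last. The oxane ring is then cut at two bonds at once, C5–C6 (alkylidene carbon to ring CH2) and O1–C2 (ring oxygen to the carbon carrying the pyridone), which lifts out the O1–C6H2 unit as (tributylstannyl)methanol, an O,C-dinucleophile.
- Enabling feature: oxane C5 is an sp2 carbon of the exocyclic triene and can be an alkenyl bromide. Oxane C2 is bonded to C3 of the 4-hydroxy-2-pyridone ring and can be the methide carbon of an ortho-quinone methide, the electrophile of the presumed biosynthetic ring closure. The two sites are 1,4-related, so a hydroxymethyl unit bridges them into a six-membered ring.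
- Further cuts: pyridone C3–oxane C2 (Knoevenagel condensation, methide stored as its ethanol adduct), oxane C4–C5 (trans-selective Negishi monoalkylation of a 1,1-dibromotriene), the diene C–C bond and the phenyl–pyridine bond (Suzuki–Miyaura couplings).
- Forward order: side chain and bromotriene first, pyridone core in parallel, union of the two, then the oxane (the only ring made) closes in the key step and the N–OH is unmasked.
- Stereochemistry: side-chain centre from (R)-2-methylbutan-1-ol; oxane C3 from methyl (S)-3-bromo-2-methylpropanoate; oxane C2 in the key step (2,3-trans, chair-controlled and thermodynamic); 5Z from the trans-selective Negishi step followed by stereoretentive coupling; E,E-diene from Takai olefination and the (E)-alkenylboronate.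

Key step: step 12

Assumption: (R)-2-methylbutan-1-ol, methyl (S)-3-bromo-2-methylpropanoate, the (E)-acetal boronate and (tributylstannyl)methanol are taken as catalogue compounds in the stated configuration.

Step 1
Reactants: 1 (R)-2-methylbutan-1-ol
Product: 2 (R)-2-methylbutanal
Conditions: TEMPO (10 mol %), PhI(OAc)2, CH2Cl2, 0 °C to rt; NaHCO3 wash; solution used directly
Reagents that add atoms: none
Why: TEMPO-catalysed oxidation (oxoammonium mechanism) stops at the aldehyde under non-basic conditions, so the α-stereocentre should survive, and the volatile aldehyde is carried on without concentration to dryness.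

Step 2
Reactants: 2 (R)-2-methylbutanal
Product: 3 (3R,1E)-1-iodo-3-methylpent-1-ene
Conditions: CrCl2, CHI3, THF–1,4-dioxane, 0 °C to rt
Reagents that add atoms: iodoform, IC(I)I
Why: Takai olefination, in which CrCl2 (divalent chromium) reduces iodoform to a geminal dichromium species that adds to the aldehyde and eliminates anti to give the (E)-alkenyl iodide without touching the α-stereocentre.

Step 3
Reactants: 3 (3R,1E)-1-iodo-3-methylpent-1-ene; 4 (E)-2-(3,3-diethoxyprop-1-en-1-yl)-4,4,5,5-tetramethyl-1,3,2-dioxaborolane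
Product: 6 (2E,4E,6R)-6-methylocta-2,4-dienal, via dienal diethyl acetal 5 (not isolated)
Conditions: Pd(PPh3)4 (5 mol %), 2 M aq NaOH, THF, 50 °C; then 1 M HCl, rt
Reagents that add atoms: water, O
Why: Suzuki–Miyaura coupling of an (E)-alkenyl iodide with an (E)-alkenylboronate goes with retention at both partners, and the acidic work-up hydrolyses the acetal to the E,E-dienal.

Step 4
Reactants: 6 (2E,4E,6R)-6-methylocta-2,4-dienal
Product: 7 (3E,5E,7R)-1,1-dibromo-7-methylnona-1,3,5-triene
Conditions: CBr4, PPh3, CH2Cl2, 0 °C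
Reagents that add atoms: carbon tetrabromide, BrC(Br)(Br)Br
Why: Corey–Fuchs (Ramirez) dibromoolefination, a Wittig reaction of the ylide Ph3P=CBr2 formed from CBr4 and PPh3, converts the aldehyde to the 1,1-dibromoalkene without affecting the diene.

Step 5
Reactants: 7 (3E,5E,7R)-1,1-dibromo-7-methylnona-1,3,5-triene; 8 methyl (S)-3-bromo-2-methylpropanoate
Product: 10 methyl (2R,4Z,6E,8E,10R)-4-bromo-2,10-dimethyldodeca-4,6,8-trienoate, via zinc homoenolate 9 (not isolated)
Conditions: 8, Zn dust, I2 (5 mol %), DMA, 70 °C; then 7, PdCl2(DPEphos) (3 mol %), THF, 0 °C to rt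
Reagents that add atoms: none
Why: Negishi coupling in which zinc insertion into the C–Br bond of 8 gives a homoenolate whose stereocentre is not the metal-bearing carbon, and oxidative addition of the palladium catalyst takes place at the less hindered C–Br bond trans to the dienyl chain, so that the alkyl group enters trans and the bromine that remains is cis to the chain (4Z).

Step 6
Reactants: 10 methyl (2R,4Z,6E,8E,10R)-4-bromo-2,10-dimethyldodeca-4,6,8-trienoate
Product: 11 (2R,4Z,6E,8E,10R)-4-bromo-2,10-dimethyldodeca-4,6,8-trienal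
Conditions: i-Bu2AlH (1.1 equiv), CH2Cl2, −78 °C; aq potassium sodium tartrate
Reagents that add atoms: none
Why: Partial reduction of a methyl ester with i-Bu2AlH, whose tetrahedral aluminium hemiacetal is stable at −78 °C and releases the aldehyde only on work-up, leaves the alkenyl bromide, the triene and the α-stereocentre intact.

Step 7
Reactants: 12 5-bromo-2,4-dimethoxypyridine; 13 phenylboronic acid
Product: 14 2,4-dimethoxy-5-phenylpyridine
Conditions: Pd(dppf)Cl2 (3 mol %), K2CO3, 1,4-dioxane–H2O, 90 °C
Reagents that add atoms: none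
Why: Suzuki–Miyaura coupling at the only C–Br bond of the pyridine installs the 5-phenyl group.

Step 8
Reactants: 14 2,4-dimethoxy-5-phenylpyridine
Product: 15 2,4-dimethoxy-5-phenylpyridine 1-oxide
Conditions: mCPBA, CH2Cl2, 0 °C to rt
Reagents that add atoms: 3-chloroperoxybenzoic acid (mCPBA), O=C(OO)c1cccc(Cl)c1
Why: Electrophilic N-oxidation of the pyridine nitrogen by the peracid installs the N–O bond before any oxidisable alkene is present in the molecule.

Step 9
Reactants: 15 2,4-dimethoxy-5-phenylpyridine 1-oxide
Product: 16 1,4-dihydroxy-5-phenylpyridin-2(1H)-one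
Conditions: 48% aq HBr, AcOH, 110 °C
Reagents that add atoms: none
Why: Bromide attacks the methyl groups of the protonated 2- and 4-methoxy groups (ether cleavage by nucleophilic substitution at methyl), and the 2-hydroxypyridine N-oxide so formed is the tautomer of the 1-hydroxy-2-pyridone.

Step 10
Reactants: 16 1,4-dihydroxy-5-phenylpyridin-2(1H)-one
Product: 17 [(4-hydroxy-2-oxo-5-phenylpyridin-1(2H)-yl)oxy]methyl 2,2-dimethylpropanoate
Conditions: chloromethyl pivalate (1.0 equiv), K2CO3 (1.0 equiv), DMF, 0 °C
Reagents that add atoms: chloromethyl 2,2-dimethylpropanoate (chloromethyl pivalate), CC(C)(C)C(=O)OCCl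
Why: O-Alkylation of the more acidic and more nucleophilic N-oxide oxygen (a cyclic hydroxamate, α-effect) with one equivalent of base and electrophile masks the N–OH as an acyloxymethyl ether that tolerates palladium, fluoride and weak acid and is removed by mild methanolysis, while the vinylogous-acid 4-OH stays free.

Step 11
Reactants: 11 (2R,4Z,6E,8E,10R)-4-bromo-2,10-dimethyldodeca-4,6,8-trienal; 17 [(4-hydroxy-2-oxo-5-phenylpyridin-1(2H)-yl)oxy]methyl 2,2-dimethylpropanoate
Product: 18 [(3-[(2R,4Z,6E,8E,10R)-4-bromo-1-ethoxy-2,10-dimethyldodeca-4,6,8-trien-1-yl]-4-hydroxy-2-oxo-5-phenylpyridin-1(2H)-yl)oxy]methyl 2,2-dimethylpropanoate (both epimers at the ether carbon)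
Conditions: Et3N (0.2 equiv), EtOH, 40 °C
Reagents that add atoms: ethanol, CCO
Why: Knoevenagel condensation at pyridone C3, the only free nucleophilic carbon, gives the ortho-quinone methide, which the solvent ethanol captures at once by oxa-Michael addition so that the methide is stored as a stable ether (the epimers at the ether carbon are of no consequence because this centre is ionised again in step 12), and the tertiary amine cannot form an enamine with the α-branched aldehyde.

Step 12
Reactants: 18 [(3-[(2R,4Z,6E,8E,10R)-4-bromo-1-ethoxy-2,10-dimethyldodeca-4,6,8-trien-1-yl]-4-hydroxy-2-oxo-5-phenylpyridin-1(2H)-yl)oxy]methyl 2,2-dimethylpropanoate; 19 (tributylstannyl)methanol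
Product: 22 [(4-hydroxy-3-[(2R,3R,5Z)-3-methyl-5-[(2E,4E,6R)-6-methylocta-2,4-dien-1-ylidene]oxan-2-yl]-2-oxo-5-phenylpyridin-1(2H)-yl)oxy]methyl 2,2-dimethylpropanoate, via allylic alcohol 20 (not isolated), via quinone methide 21 (not isolated)
Conditions: Pd(P(t-Bu)3)2 (5 mol %), CsF, 1,4-dioxane, 45 °C; then AcOH, 60 °C
Reagents that add atoms: none
Why: Oxidative addition of the alkenyl C–Br bond of 18 to zerovalent palladium, fluoride-assisted transfer of the hydroxymethyl group of 19 from tin and reductive elimination form the oxane C5–C6 bond with retention of the 4Z geometry (allylic alcohol 20); acetic acid then ionises the ethoxy group next to pyridone C3, the 4-hydroxy-2-pyridone passes into its ortho-quinone methide 21 as in the presumed biosynthesis, and the new primary hydroxyl adds to the methide carbon to form the O1–C2 bond. The closest known reaction types are the Kosugi–Migita–Stille hydroxymethylation of alkenyl halides with 19 and the oxa-Michael capture of pyridone and coumarin ortho-quinone methides by alcohols. The one ring formed closes in the 6-exo-trig mode, the oxygen attacking the exocyclic methide carbon. The new stereocentre at oxane C2 is controlled by the methyl-bearing C3: a chair transition state with methyl and pyridone both equatorial leads to the 2,3-trans (2R,3R) isomer, and since the oxa-Michael addition is reversible in the acidic medium the same isomer is also the thermodynamic product. The step needs retention at the dien-2-yl palladium intermediate, which the bulky electron-rich P(t-Bu)3 ligand should secure by making transmetalation and reductive elimination faster than isomerisation, and it needs oxygen capture of 21 to outrun tautomerisation to a 3-alkenylpyridone, which the substrate secures because the hydroxyl is delivered through a six-membered transition state while the trans relation of the ring-forming chain and the dienyl chain across the alkene keeps the triene out of reach of the methide.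

Step 13
Reactants: 22 [(4-hydroxy-3-[(2R,3R,5Z)-3-methyl-5-[(2E,4E,6R)-6-methylocta-2,4-dien-1-ylidene]oxan-2-yl]-2-oxo-5-phenylpyridin-1(2H)-yl)oxy]methyl 2,2-dimethylpropanoate
Product: 23 1,4-dihydroxy-3-[(2R,3R,5Z)-3-methyl-5-[(2E,4E,6R)-6-methylocta-2,4-dien-1-ylidene]oxan-2-yl]-5-phenylpyridin-2(1H)-one
Conditions: NaOMe (2.5 equiv), MeOH, 0 °C to rt; then AcOH
Reagents that add atoms: none
Why: Methoxide cleaves the pivalate ester (transesterification) and the resulting N-O-hemiacetal loses formaldehyde to free the N–OH, under basic conditions that leave the acid-sensitive trienyl allylic ether, the triene geometry and both ring stereocentres untouched.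

**Compound list**

1 | (R)-2-methylbutan-1-ol | CC[C@@H](C)CO | starting material
2 | (R)-2-methylbutanal | CC[C@@H](C)C=O | intermediate
3 | (3R,1E)-1-iodo-3-methylpent-1-ene | CC[C@@H](C)/C=C/I | intermediate
4 | (E)-2-(3,3-diethoxyprop-1-en-1-yl)-4,4,5,5-tetramethyl-1,3,2-dioxaborolane | CCOC(OCC)/C=C/B1OC(C)(C)C(C)(C)O1 | starting material
5 | (2E,4E,6R)-1,1-diethoxy-6-methylocta-2,4-diene | CC[C@@H](C)/C=C/C=C/C(OCC)OCC | intermediate
6 | (2E,4E,6R)-6-methylocta-2,4-dienal | CC[C@@H](C)/C=C/C=C/C=O | intermediate
7 | (3E,5E,7R)-1,1-dibromo-7-methylnona-1,3,5-triene | CC[C@@H](C)/C=C/C=C/C=C(Br)Br | intermediate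
8 | methyl (S)-3-bromo-2-methylpropanoate | COC(=O)[C@H](C)CBr | starting material
9 | bromo[(2S)-3-methoxy-2-methyl-3-oxopropyl]zinc | COC(=O)[C@H](C)C[Zn]Br | intermediate
10 | methyl (2R,4Z,6E,8E,10R)-4-bromo-2,10-dimethyldodeca-4,6,8-trienoate | COC(=O)[C@H](C)C/C(Br)=C/C=C/C=C/[C@H](C)CC | intermediate
11 | (2R,4Z,6E,8E,10R)-4-bromo-2,10-dimethyldodeca-4,6,8-trienal | O=C[C@H](C)C/C(Br)=C/C=C/C=C/[C@H](C)CC | intermediate
12 | 5-bromo-2,4-dimethoxypyridine | COc1cc(OC)c(Br)cn1 | starting material
13 | phenylboronic acid | OB(O)c1ccccc1 | starting material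
14 | 2,4-dimethoxy-5-phenylpyridine | COc1cc(OC)c(-c2ccccc2)cn1 | intermediate
15 | 2,4-dimethoxy-5-phenylpyridine 1-oxide | COc1cc(OC)c(-c2ccccc2)c[n+]1[O-] | intermediate
16 | 1,4-dihydroxy-5-phenylpyridin-2(1H)-one | O=c1cc(O)c(-c2ccccc2)cn1O | intermediate
17 | [(4-hydroxy-2-oxo-5-phenylpyridin-1(2H)-yl)oxy]methyl 2,2-dimethylpropanoate | CC(C)(C)C(=O)OCOn1cc(-c2ccccc2)c(O)cc1=O | intermediate
18 | [(3-[(2R,4Z,6E,8E,10R)-4-bromo-1-ethoxy-2,10-dimethyldodeca-4,6,8-trien-1-yl]-4-hydroxy-2-oxo-5-phenylpyridin-1(2H)-yl)oxy]methyl 2,2-dimethylpropanoate (epimers at the ether carbon) | CCOC(c1c(O)c(-c2ccccc2)cn(OCOC(=O)C(C)(C)C)c1=O)[C@H](C)C/C(Br)=C/C=C/C=C/[C@H](C)CC | intermediate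
19 | (tributylstannyl)methanol | CCCC[Sn](CCCC)(CCCC)CO | starting material
20 | [(3-[(2R,4Z,6E,8E,10R)-1-ethoxy-4-(hydroxymethyl)-2,10-dimethyldodeca-4,6,8-trien-1-yl]-4-hydroxy-2-oxo-5-phenylpyridin-1(2H)-yl)oxy]methyl 2,2-dimethylpropanoate | CCOC(c1c(O)c(-c2ccccc2)cn(OCOC(=O)C(C)(C)C)c1=O)[C@H](C)C/C(CO)=C/C=C/C=C/[C@H](C)CC | intermediate
21 | [(3-[(2R,4Z,6E,8E,10R)-4-(hydroxymethyl)-2,10-dimethyldodeca-4,6,8-trien-1-ylidene]-2,4-dioxo-5-phenyl-3,4-dihydropyridin-1(2H)-yl)oxy]methyl 2,2-dimethylpropanoate | O=C1C(=C[C@H](C)C/C(CO)=C/C=C/C=C/[C@H](C)CC)C(=O)N(OCOC(=O)C(C)(C)C)C=C1c2ccccc2 | intermediate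
22 | [(4-hydroxy-3-[(2R,3R,5Z)-3-methyl-5-[(2E,4E,6R)-6-methylocta-2,4-dien-1-ylidene]oxan-2-yl]-2-oxo-5-phenylpyridin-1(2H)-yl)oxy]methyl 2,2-dimethylpropanoate | CC[C@@H](C)/C=C/C=C/C=C1\CO[C@@H](c2c(O)c(-c3ccccc3)cn(OCOC(=O)C(C)(C)C)c2=O)[C@H](C)C1 | intermediate
23 | 1,4-dihydroxy-3-[(2R,3R,5Z)-3-methyl-5-[(2E,4E,6R)-6-methylocta-2,4-dien-1-ylidene]oxan-2-yl]-5-phenylpyridin-2(1H)-one | CC[C@@H](C)/C=C/C=C/C=C1\CO[C@@H](c2c(O)c(-c3ccccc3)cn(O)c2=O)[C@H](C)C1 | target

**Step count and risks**

Total steps: 13. Longest linear sequence: 9 steps (steps 1 to 6, then 11 to 13).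

Steps most likely to fail:

Step 12. What may go wrong: isomerisation of the dien-2-yl palladium intermediate before transmetalation, which would erode the 5Z geometry, or slow coupling next to the free pyridone. The fallback avoids palladium at this carbon and sets out from 10. LiOH in THF–H2O should give the carboxylic acid F1. t-BuLi (3 equiv, THF, −78 °C) should deprotonate the acid and exchange bromine for lithium with retention, and gaseous formaldehyde should then give the hydroxy acid F2. EDC·HCl and DMAP should close F2 to the lactone F3, and i-Bu2AlH at −78 °C should give the lactol F4. Condensation of F4 with 17 (Et3N cat., EtOH, 50 °C; Knoevenagel condensation of the open hydroxy aldehyde, then oxa-Michael closure) comes back to the route at 22.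

Step 11. What may go wrong: enolisation of the α-branched aldehyde or tautomerisation of the transient quinone methide to a 3-alkenylpyridone, both of which erode the methyl-bearing stereocentre, and double addition of the pyridone to the methide. The fallback sets out from 11 and 17. An amine-free three-component condensation with benzenesulfinic acid (CH2Cl2, rt), in which the strongly nucleophilic sulfinate traps the methide faster than an alcohol can, should give the sulfone F5. Under the palladium and CsF conditions of step 12 with 19, F5 should be hydroxymethylated to the sulfone F6; fluoride-induced loss of benzenesulfinate then gives 21, and ring closure comes back to the route at 22.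

Step 5. What may go wrong: slow transmetalation of the ester-chelated zinc homoenolate, and a second substitution at the remaining C–Br bond. The fallback sets out from 7. The known iodide (S)-tert-butyl(3-iodo-2-methylpropoxy)dimethylsilane F7 is converted (t-BuLi, then ZnCl2) to the non-chelating zinc reagent F8, and Negishi coupling with 7 under the same catalyst should give the silyl ether F9. Bu4NF should give the alcohol F10, and Dess–Martin oxidation comes back to the route at 11.

**Further compounds**

F1 | step 12 | (2R,4Z,6E,8E,10R)-4-bromo-2,10-dimethyldodeca-4,6,8-trienoic acid | OC(=O)[C@H](C)C/C(Br)=C/C=C/C=C/[C@H](C)CC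
F2 | step 12 | (2R,4Z,6E,8E,10R)-4-(hydroxymethyl)-2,10-dimethyldodeca-4,6,8-trienoic acid | OC(=O)[C@H](C)C/C(CO)=C/C=C/C=C/[C@H](C)CC
F3 | step 12 | (3R,5Z)-3-methyl-5-[(2E,4E,6R)-6-methylocta-2,4-dien-1-ylidene]oxan-2-one | CC[C@@H](C)/C=C/C=C/C=C1\COC(=O)[C@H](C)C1
F4 | step 12 | (3R,5Z)-3-methyl-5-[(2E,4E,6R)-6-methylocta-2,4-dien-1-ylidene]oxan-2-ol (both anomers) | CC[C@@H](C)/C=C/C=C/C=C1\COC(O)[C@H](C)C1
F5 | step 11 | [(3-[(2R,4Z,6E,8E,10R)-4-bromo-2,10-dimethyl-1-(phenylsulfonyl)dodeca-4,6,8-trien-1-yl]-4-hydroxy-2-oxo-5-phenylpyridin-1(2H)-yl)oxy]methyl 2,2-dimethylpropanoate | O=S(=O)(c1ccccc1)C(c1c(O)c(-c2ccccc2)cn(OCOC(=O)C(C)(C)C)c1=O)[C@H](C)C/C(Br)=C/C=C/C=C/[C@H](C)CC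
F6 | step 11 | [(4-hydroxy-3-[(2R,4Z,6E,8E,10R)-4-(hydroxymethyl)-2,10-dimethyl-1-(phenylsulfonyl)dodeca-4,6,8-trien-1-yl]-2-oxo-5-phenylpyridin-1(2H)-yl)oxy]methyl 2,2-dimethylpropanoate | O=S(=O)(c1ccccc1)C(c1c(O)c(-c2ccccc2)cn(OCOC(=O)C(C)(C)C)c1=O)[C@H](C)C/C(CO)=C/C=C/C=C/[C@H](C)CC
F7 | step 5 | (S)-tert-butyl(3-iodo-2-methylpropoxy)dimethylsilane | CC(C)(C)[Si](C)(C)OC[C@H](C)CI
F8 | step 5 | [(2S)-3-(tert-butyldimethylsilyloxy)-2-methylpropyl]zinc iodide | CC(C)(C)[Si](C)(C)OC[C@H](C)C[Zn]I
F9 | step 5 | tert-butyl{[(2R,4Z,6E,8E,10R)-4-bromo-2,10-dimethyldodeca-4,6,8-trien-1-yl]oxy}dimethylsilane | CC(C)(C)[Si](C)(C)OC[C@H](C)C/C(Br)=C/C=C/C=C/[C@H](C)CC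
F10 | step 5 | (2R,4Z,6E,8E,10R)-4-bromo-2,10-dimethyldodeca-4,6,8-trien-1-ol | OC[C@H](C)C/C(Br)=C/C=C/C=C/[C@H](C)CC
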